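**Remarks and assumptions**

- Atom labels: lactone O1, C2(=O), C3=C4, C5, C6; side chain C1'=C2', C3', C4'(OAc), C5', C6'(OH), C7', C8'(OH), C9', C10'(Ph).
- Check of the plan: the three coupling components and the coupling product map onto the target with 6S, 4'R, 6'R, 8'R, an E-alkene and a 1,3-syn acetonide. No structural correction is required.
- Descriptor note: the dioxane carbon that becomes C6' is written 4R or 4S depending on its neighbours (a priority change only). Its configuration never changes.
- (+)-Diisopinocampheylborane, (+)-Ipc2BH, crystallised from (−)-α-pinene and BH3·SMe2, is treated as a stock reagent.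
- Assumed sense of induction: isopinocampheyl allylboranes from (+)-α-pinene add to the Si face of an aldehyde, so the reagent from (−)-α-pinene is assigned for 6S. If the sense were the opposite, the enantiomeric borane would be used and nothing else changes.

## Structural features

The target is a 6-substituted 5,6-dihydro-2H-pyran-2-one (O1, C2 to C6) whose C6 carries a ten-carbon chain, C1' to C10', that ends in a phenyl ring. Ring and chain are joined through C6–C1'; C1'=C2' is an E-alkene, C4' bears an acetate, and C6' and C8' bear free hydroxyls. There are four stereocentres: C6 (S), C4' (R), C6' (R) and C8' (R). C6' and C8' are 1,3-syn, C4' and C6' are 1,3-anti, and C6 and C4' are 1,5-anti across the alkene. The fragile groups are the conjugated lactone (a Michael acceptor with an allylic, acyloxy-bearing C6), the acetate next to a free 1,3-diol (acyl migration) and any β-hydroxy carbonyl intermediate (loss of water). The real difficulty is the remote C6/C4' relationship across an open-chain E-olefin, where no ring can relay stereochemistry, together with telling four oxygens apart (one in the lactone, one acetylated, two free). The syn-diol at C6'/C8' is routine by comparison. The key step exploits the unit C6(O)–C1'=C2'–C3'–C4'(O), an (E)-pent-2-ene-1,5-diol: its three inner carbons come from a bis-boron linchpin and its two carbinol carbons from two aldehydes.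

## Logic of the disconnections

**29 to 28.** The two C–O bonds between the isopropylidene carbon and O6'/O8' are the last to be cleaved in the forward sense. Masking these two hydroxyls leaves O4' as the only one that can be acylated. The demand on the forward step is a hydrolysis mild enough to leave the acetate in place and the lactone closed.

**28 to 27.** The O4'–acyl bond is cut. The acetate is put on when the C4' hydroxyl is the only free hydroxyl in the molecule, so no selectivity is needed. The forward step must avoid strong base because of the lactone.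

**27 to 25 (through 26).** C3=C4 and O1–C2 are cut, which removes the ring and the enoate and leaves an open-chain β-hydroxy aldehyde. Only O6 can reach the ester of a Z-enoate through a six-membered ring, so the lactonisation itself tells O6 from O4' without a protecting group. This replaces the tactic of tying O6 to the benzyl ether as an arylidene acetal, whose later hydrolysis would have to spare the isopropylidene acetal and cannot be relied on to do so. The forward step must be Z-selective and must not dehydrate the aldehyde.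

**25 to 24 to 23.** No skeletal bond is cut; the oxidation level at C4 and the O4–benzyl bond are adjusted. The forward steps need cleavage of the ether without capture of the benzylic cation by O6, and oxidation of the primary hydroxyl in the presence of two secondary ones.

**23 to 14, 19 and 10.** C6–C1' and C3'–C4' are cut. This one operation accounts for both carbinols, the E-alkene and the 1,5-anti relationship. It leaves three fragments, of which only 10 is chiral. The forward step needs reagent-controlled face selectivity at C6, a chair relay from C1' to C4', and E-geometry.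

**10 to 9 to 8 to 7.** The oxidation level at C4' and the two acetal C–O bonds are adjusted. The syn-diol is locked as a chair dioxane that survives hydride, oxidant and borane. The aldehyde must be made without β-elimination.

**7 to 5.** The C6'–H bond is cut. The existing C8' hydroxyl directs the new carbinol, so the forward step is a 1,3-syn selective ketone reduction.

**5 to 2 and 3.** The C5'–C6' bond is cut. A two-carbon ester enolate is added to an ester carbonyl, and the forward step must tolerate the free hydroxyl of 2.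

**2 to 1.** The C8'–H bond is cut. The first stereocentre is set by a catalytic enantioselective reduction of an achiral keto ester.

**14 to 13 to 11.** One O–benzyl bond and the oxidation level of one terminus are adjusted. A symmetrical diol must be mono-protected.

**19 to 18 to 15.** The B–O bonds and the C1'–B bond are cut. The three-carbon linchpin is reached from a three-carbon halide through an allenyl metal species.

## Other disconnections considered

**Alternative 1:** The cut is the O–C9' bond of a seven-membered lactone, which traces the C4'–C9' segment and its syn-diol back to the meso ketone (1R,5S)-3,3-dimethyl-2,4-dioxabicyclo[3.3.1]nonan-7-one A1. In the forward sense a cyclohexanone-monooxygenase-type flavin enzyme, with reduced nicotinamide cofactor and air, would insert oxygen next to one of the two enantiotopic methylene groups. The product would be 8,8-dimethyl-3,7,9-trioxabicyclo[4.3.1]decan-4-one A2 (carbonyl carbon C4', OCH2 carbon C9').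

- In its favour: both carbinol centres would be fixed in one catalytic, aerobic event at ambient temperature from an achiral substrate; the two termini would be differentiated at once; and a desymmetrisation has no theoretical yield ceiling.
- Against it here: C9' would arrive bearing oxygen, whereas the target needs C9' as a plain methylene bonded to benzylic C10'. The lactone would have to be opened, the primary alcohol activated and a benzyl nucleophile coupled, about three extra steps. An enzyme with the right enantiotopic preference for this rigid bicycle would have to be found. The step also says nothing about C6, C4', the alkene or the lactone, so a fragment union is still needed.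
- Comparison: on structure it would replace only steps 1 to 4 of the chosen route. On mechanism it is enzyme-controlled group selection against ligand-controlled hydrogenation plus chelation-controlled reduction. On step economy the way to an equivalent of 10 would be longer, roughly eight to nine steps against six. It is the better of the two in atom economy and in avoiding stoichiometric boron and a cryogenic reduction. It is the equal of the chosen plan in that the stereo-defining event is catalytic, as is step 1.

**Alternative 2:** The cuts are C5'–C6' and C6'–C7'. In the forward sense lithiated 2-(tert-butyldimethylsilyl)-1,3-dithiane A3 would open (2R)-2-(2-phenylethyl)oxirane A4 at its CH2. A polar phosphoramide additive would then trigger a 1,4-Brook shift of silicon to O8', and the regenerated dithiane anion would open (2R)-2-(prop-2-en-1-yl)oxirane A5. The product would be (2R)-1-{2-[(2R)-2-(tert-butyldimethylsilyloxy)-4-phenylbutyl]-1,3-dithian-2-yl}pent-4-en-2-ol A6.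

- In its favour: two C–C bonds in one pot, both carbinols from enantiopure epoxides, and a terminal alkene as a handle for C1'=C2'.
- Against it here: C6' is left as a masked ketone, so dithiane removal and a directed 1,3-reduction are still required, with a risk of β-elimination if the acetate is already in place. The additive is a carcinogen and alkyllithium chemistry at low temperature is needed. C6, the E-alkene and the lactone remain to be made, most plausibly by cross-metathesis, which would be expected to give a less clean E/Z outcome than a chair-controlled allylboration.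
- Comparison: on structure it covers C4' to C10', whereas the chosen key step covers C6, C4' and the alkene. On mechanism it relies on substrate chirality carried in from the epoxides, against reagent control followed by chirality transfer. On step economy it would be about the same or slightly longer. It is the equal of the chosen plan in convergency, since both are three-component one-pot unions. It is the better in oxygen differentiation: O4' would be born free and O8' silylated, whereas the chosen plan must tell O6 from O4' by lactonisation. The chosen plan is stronger on alkene geometry and on C6.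

**Alternative 3:** The cuts are C5–C6 and O1–C2. In the forward sense (E)-1-methoxybuta-1,3-diene A7 would add across the aldehyde C=O of (2R,4E)-1-[(4R,6R)-2,2-dimethyl-6-(2-phenylethyl)-1,3-dioxan-4-yl]-6-oxohex-4-en-2-yl acetate A8 under a chiral tridentate Schiff-base chromium chloride catalyst (trivalent chromium). The product would be the lactol methyl ether (2R,4E)-1-[(4R,6R)-2,2-dimethyl-6-(2-phenylethyl)-1,3-dioxan-4-yl]-5-[(2S)-6-methoxy-3,6-dihydro-2H-pyran-2-yl]pent-4-en-2-yl acetate A9, whose anomeric centre is erased later by oxidation.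

- In its favour: a catalytic, fully atom-economical cycloaddition that would build the ring and set C6 in one late step.
- Against it here: A8 is a conjugated aldehyde, a weaker heterodienophile than a saturated one, and its C=C could compete as a carbon dienophile. Its γ-methylene and δ-acetate invite vinylogous elimination. The alkene and C4' would have to be made separately (allylation, acetylation, cross-metathesis). A9 would still need acetal hydrolysis and lactol oxidation in a molecule that also holds an acid-labile isopropylidene acetal.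
- Comparison: on structure it closes the ring by cycloaddition where the chosen plan closes it by olefination and lactonisation. On mechanism it is a catalyst-controlled [4+2] addition against two chair allylborations. On step economy it is about equal, six to seven steps from 10 against six. It is the better of the two in oxygen differentiation, since O6 would be born as the ring oxygen and O4' would be acetylated before any second hydroxyl exists. It is also the better in using a catalytic instead of a stoichiometric chiral controller. The chosen plan is stronger in setting the E-alkene and both carbinols together and in avoiding the sensitive enal.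

Key step: step 11

## Route

Step 1
Reactants: 1 ethyl 3-oxo-5-phenylpentanoate
Product: 2 ethyl (3R)-3-hydroxy-5-phenylpentanoate
Conditions: H2 (10 atm), RuCl2[(R)-BINAP] (0.1 mol %), EtOH, 80 °C
Reagents that add atoms: none
Why: Noyori asymmetric hydrogenation of a β-keto ester; the ester carbonyl chelates divalent ruthenium and the (R)-BINAP ligand should direct hydride to the ketone face that gives the 3R carbinol, the future C8'.

Step 2
Reactants: 2 ethyl (3R)-3-hydroxy-5-phenylpentanoate; 3 tert-butyl acetate
Product: 5 tert-butyl (5R)-5-hydroxy-3-oxo-7-phenylheptanoate, via tert-butyl acetate lithium enolate 4 (not isolated)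
Conditions: LiN(iPr)2 (3.3 equiv), 3 (3.3 equiv), THF, −78 °C; then 2, −78 → −20 °C; AcOH
Reagents that add atoms: none
Why: Crossed Claisen condensation: one equivalent of 4 deprotonates the hydroxyl, a second acylates at the ethyl ester, and the product rests as its enolate, which protects it from further attack; the stereocentre is not touched.

Step 3
Reactants: 5 tert-butyl (5R)-5-hydroxy-3-oxo-7-phenylheptanoate
Product: 7 tert-butyl (3R,5R)-3,5-dihydroxy-7-phenylheptanoate, via diethylboron chelate of the hydroxy ketone 6 (not isolated)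
Conditions: Et2BOMe (1.1 equiv), THF/MeOH (4:1), −78 °C; NaBH4, −78 °C; MeOH azeotrope
Reagents that add atoms: none
Why: Narasaka–Prasad reduction: boron ties the hydroxyl and the ketone into a six-membered half-chair 6, and external hydride attacks axially, which should give the 1,3-syn diol (new centre 3R, the future C6').

Step 4
Reactants: 7 tert-butyl (3R,5R)-3,5-dihydroxy-7-phenylheptanoate
Product: 8 tert-butyl 2-[(4R,6R)-2,2-dimethyl-6-(2-phenylethyl)-1,3-dioxan-4-yl]acetate
Conditions: 2,2-dimethoxypropane, PPTS (cat.), CH2Cl2, rt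
Reagents that add atoms: 2,2-dimethoxypropane, COC(C)(C)OC
Why: Acid-catalysed transacetalisation; the syn-diol gives a chair dioxane with both ring substituents equatorial, so the acetal should form readily and be robust.

Step 5
Reactants: 8 tert-butyl 2-[(4R,6R)-2,2-dimethyl-6-(2-phenylethyl)-1,3-dioxan-4-yl]acetate
Product: 9 2-[(4S,6R)-2,2-dimethyl-6-(2-phenylethyl)-1,3-dioxan-4-yl]ethan-1-ol
Conditions: LiAlH4, THF, 0 °C; then H2O, NaOH (15% aq), H2O
Reagents that add atoms: none
Why: Hydride reduction of the ester to the primary alcohol; the acetal is inert to hydride and the basic work-up keeps it intact (the change from 4R to 4S is a priority change only).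

Step 6
Reactants: 9 2-[(4S,6R)-2,2-dimethyl-6-(2-phenylethyl)-1,3-dioxan-4-yl]ethan-1-ol
Product: 10 2-[(4R,6R)-2,2-dimethyl-6-(2-phenylethyl)-1,3-dioxan-4-yl]acetaldehyde
Conditions: Dess–Martin periodinane, pyridine, CH2Cl2, 0 °C → rt
Reagents that add atoms: none
Why: Dess–Martin oxidation under buffered, non-basic conditions should give the β-alkoxy aldehyde without β-elimination or loss of the acetal; the aldehyde is used without storage.

Step 7
Reactants: 11 propane-1,3-diol
Product: 13 3-[(4-methoxyphenyl)methoxy]propan-1-ol, via sodium 3-hydroxypropan-1-olate 12 (not isolated)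
Conditions: 11 (3 equiv), NaH (1.0 equiv), THF/DMF, 0 °C; 4-methoxybenzyl chloride (1.0 equiv), Bu4NI (cat.), 0 °C → rt
Reagents that add atoms: 4-methoxybenzyl chloride, COc1ccc(CCl)cc1
Why: Williamson etherification; the excess of the symmetrical diol and one equivalent of base favour the mono-ether, which is separated from unreacted diol by extraction.

Step 8
Reactants: 13 3-[(4-methoxyphenyl)methoxy]propan-1-ol
Product: 14 3-[(4-methoxyphenyl)methoxy]propanal
Conditions: TEMPO (cat.), PhI(OAc)2 (1.1 equiv), CH2Cl2, rt
Reagents that add atoms: none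
Why: Oxoammonium-mediated oxidation of a primary alcohol stops at the aldehyde in the absence of water and avoids the base that would eliminate the β-alkoxy group.

Step 9
Reactants: 15 propargyl bromide
Product: 18 propa-1,2-dienylboronic acid, via propa-1,2-dienylmagnesium bromide 16 (not isolated), via dimethyl propa-1,2-dienylboronate 17 (not isolated)
Conditions: Mg, ZnBr2 (cat.), Et2O, 0 °C; B(OMe)3, −78 °C; HCl (1 M aq), 0 °C
Reagents that add atoms: trimethyl borate, COB(OC)OC; water, O
Why: Grignard formation from the propargylic halide (used as a toluene solution, with mercury-free zinc dibromide activation) gives the allenyl magnesium species, and borylation followed by hydrolysis is the known preparation of the allenylboronic acid.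

Step 10
Reactants: 18 propa-1,2-dienylboronic acid
Product: 19 5,5-dimethyl-2-(propa-1,2-dienyl)-1,3,2-dioxaborinane
Conditions: 2,2-dimethylpropane-1,3-diol, MgSO4, Et2O, rt
Reagents that add atoms: 2,2-dimethylpropane-1,3-diol, OCC(C)(C)CO
Why: Condensation of the boronic acid with a 1,3-diol; the small six-membered ester is chosen on purpose, because a hindered ester would push the α-substituent of the later allylboronate into the axial position and erode E-selectivity.

Step 11
Reactants: 19 5,5-dimethyl-2-(propa-1,2-dienyl)-1,3,2-dioxaborinane; 14 3-[(4-methoxyphenyl)methoxy]propanal; 10 2-[(4R,6R)-2,2-dimethyl-6-(2-phenylethyl)-1,3-dioxan-4-yl]acetaldehyde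
Product: 23 (3S,4E,7R)-8-[(4S,6R)-2,2-dimethyl-6-(2-phenylethyl)-1,3-dioxan-4-yl]-1-[(4-methoxyphenyl)methoxy]oct-4-ene-3,7-diol, via E-gamma-boryl allyldiisopinocampheylborane 20 (not isolated), via alpha-boryl homoallyl borinate 21 (not isolated), via O-borylated diol 22 (not isolated)
Conditions: (+)-Ipc2BH [from (−)-α-pinene] (1.4 equiv), 19 (1.5 equiv), Et2O, −25 → 0 °C; 14 (1.45 equiv), −78 °C; 10 (1.0 equiv), −78 → 23 °C, 24 h; NaOH (3 M aq), H2O2 (30%), 0 °C → rt
Reagents that add atoms: none
Why: (+)-Ipc2BH hydroborates the terminal C=C of 19 with boron on CH2, and reversible 1,3-boratropic shifts collect the adduct as the E-configured reagent 20. At −78 °C the dialkylborane end of 20 allylborates 14 through a Zimmerman–Traxler chair with the aldehyde chain equatorial, forming C6–C1'; the isopinocampheyl groups select the aldehyde face that gives 6S (reagent control), and the E-geometry of 20 places O6 and the C1' boron anti in 21. The boronate 21 is far less Lewis acidic and reacts only on warming, when it allylborates 10 through a second chair in which the C1' substituent sits equatorial, a preference secured by the small, unhindered dioxaborinane ester. In that chair the C3'–C4' bond forms on the face of the allyl unit that carries boron, so C1'=C2' emerges E and the C1' configuration is relayed to C4' as R, which is the 1,5-anti diol. No ring is closed; two skeletal bonds and two stereocentres are made. The closest known reaction type is the one-pot double allylboration of two aldehydes with an E-γ-(dialkoxyboryl)allyldiisopinocampheylborane, which gives (E)-pent-2-ene-1,5-anti-diols. The step needs face selectivity at C6, E-selectivity, the 1,5-anti relay and an override of the β-alkoxy bias of 10; the first three rest on the two chairs, the last on the fact that a closed, non-chelating boron transition state feels a β-stereocentre only weakly. Chemoselectivity between the aldehydes rests on stoichiometry: 14 is in slight excess over the borane, so no dialkylallylborane survives to consume 10, and 21 is in excess over 10, the limiting component.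

Step 12
Reactants: 23 (3S,4E,7R)-8-[(4S,6R)-2,2-dimethyl-6-(2-phenylethyl)-1,3-dioxan-4-yl]-1-[(4-methoxyphenyl)methoxy]oct-4-ene-3,7-diol
Product: 24 (3S,4E,7R)-8-[(4S,6R)-2,2-dimethyl-6-(2-phenylethyl)-1,3-dioxan-4-yl]oct-4-ene-1,3,7-triol
Conditions: DDQ (1.2 equiv), CH2Cl2/pH 7 phosphate buffer (10:1), 0 °C
Reagents that add atoms: none
Why: Oxidative cleavage of the 4-methoxybenzyl ether: hydride abstraction gives an oxocarbenium ion that water in the buffered two-phase medium should hydrolyse before O6 can close an arylidene acetal; the acetonide, the isolated alkene and the unactivated allylic alcohol are expected to be inert at 0 °C.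

Step 13
Reactants: 24 (3S,4E,7R)-8-[(4S,6R)-2,2-dimethyl-6-(2-phenylethyl)-1,3-dioxan-4-yl]oct-4-ene-1,3,7-triol
Product: 25 (3S,4E,7R)-8-[(4S,6R)-2,2-dimethyl-6-(2-phenylethyl)-1,3-dioxan-4-yl]-3,7-dihydroxyoct-4-enal
Conditions: TEMPO (0.1 equiv), PhI(OAc)2 (1.1 equiv), CH2Cl2, 0 °C → rt
Reagents that add atoms: none
Why: The bulky oxoammonium oxidant discriminates in favour of the primary hydroxyl over the two secondary ones, and no lactol can form from a 1,3-hydroxy aldehyde, so oxidation should stop at the aldehyde; 25 is taken on crude and cold to avoid loss of water.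

Step 14
Reactants: 25 (3S,4E,7R)-8-[(4S,6R)-2,2-dimethyl-6-(2-phenylethyl)-1,3-dioxan-4-yl]-3,7-dihydroxyoct-4-enal
Product: 27 (6S)-6-[(1E,4R)-5-[(4S,6R)-2,2-dimethyl-6-(2-phenylethyl)-1,3-dioxan-4-yl]-4-hydroxypent-1-en-1-yl]-5,6-dihydro-2H-pyran-2-one, via Z-enoate methyl ester 26 (not isolated)
Conditions: (CF3CH2O)2P(O)CH2CO2Me, KN(SiMe3)2, 18-crown-6, THF, −78 °C; then PPTS (cat.), CH2Cl2, rt
Reagents that add atoms: methyl 2-[bis(2,2,2-trifluoroethoxy)phosphoryl]acetate, COC(=O)CP(=O)(OCC(F)(F)F)OCC(F)(F)F
Why: Still–Gennari Z-selective Horner–Wadsworth–Emmons olefination: the electron-poor phosphonate collapses fast from the kinetic adduct and should give the Z-enoate 26 at −78 °C, where the weakly basic phosphonate anion should not dehydrate the aldehyde. Only O6 can reach the ester through a six-membered ring, so acid-catalysed lactonisation gives 27 and leaves the C4' hydroxyl free, which is what tells the two carbinols apart.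

Step 15
Reactants: 27 (6S)-6-[(1E,4R)-5-[(4S,6R)-2,2-dimethyl-6-(2-phenylethyl)-1,3-dioxan-4-yl]-4-hydroxypent-1-en-1-yl]-5,6-dihydro-2H-pyran-2-one
Product: 28 (2R,4E)-1-[(4R,6R)-2,2-dimethyl-6-(2-phenylethyl)-1,3-dioxan-4-yl]-5-[(2S)-6-oxo-3,6-dihydro-2H-pyran-2-yl]pent-4-en-2-yl acetate
Conditions: Ac2O, pyridine, DMAP (cat.), CH2Cl2, 0 °C → rt
Reagents that add atoms: acetic anhydride, CC(=O)OC(C)=O
Why: DMAP-catalysed acylation of the only free hydroxyl; the weakly basic medium should leave the lactone intact and no stereocentre is touched.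

Step 16
Reactants: 28 (2R,4E)-1-[(4R,6R)-2,2-dimethyl-6-(2-phenylethyl)-1,3-dioxan-4-yl]-5-[(2S)-6-oxo-3,6-dihydro-2H-pyran-2-yl]pent-4-en-2-yl acetate
Product: 29 (6S)-6-[(1E,4R,6R,8R)-4-acetoxy-6,8-dihydroxy-10-phenyldec-1-en-1-yl]-5,6-dihydro-2H-pyran-2-one
Conditions: AcOH/H2O (4:1), 40 °C
Reagents that add atoms: none
Why: Acid hydrolysis of the isopropylidene acetal; a weak aqueous acid without base or alcohol solvent is chosen so that the acetate should stay on O4' and the lactone should stay closed.

## Compound list

1 | ethyl 3-oxo-5-phenylpentanoate | CCOC(=O)CC(=O)CCc1ccccc1 | starting material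
2 | ethyl (3R)-3-hydroxy-5-phenylpentanoate | CCOC(=O)C[C@H](O)CCc1ccccc1 | intermediate
3 | tert-butyl acetate | CC(=O)OC(C)(C)C | starting material
4 | lithium enolate of tert-butyl acetate (lithium 1-tert-butoxyethen-1-olate) | [Li]OC(=C)OC(C)(C)C | intermediate (not isolated)
5 | tert-butyl (5R)-5-hydroxy-3-oxo-7-phenylheptanoate | CC(C)(C)OC(=O)CC(=O)C[C@H](O)CCc1ccccc1 | intermediate
6 | tert-butyl (5R)-5-(diethylboranyloxy)-3-oxo-7-phenylheptanoate (boron chelated by the ketone oxygen) | CCB(CC)O[C@H](CCc1ccccc1)CC(=O)CC(=O)OC(C)(C)C | intermediate (not isolated)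
7 | tert-butyl (3R,5R)-3,5-dihydroxy-7-phenylheptanoate | CC(C)(C)OC(=O)C[C@H](O)C[C@H](O)CCc1ccccc1 | intermediate
8 | tert-butyl 2-[(4R,6R)-2,2-dimethyl-6-(2-phenylethyl)-1,3-dioxan-4-yl]acetate | CC(C)(C)OC(=O)C[C@H]1C[C@@H](CCc2ccccc2)OC(C)(C)O1 | intermediate
9 | 2-[(4S,6R)-2,2-dimethyl-6-(2-phenylethyl)-1,3-dioxan-4-yl]ethan-1-ol | OCC[C@H]1C[C@@H](CCc2ccccc2)OC(C)(C)O1 | intermediate
10 | 2-[(4R,6R)-2,2-dimethyl-6-(2-phenylethyl)-1,3-dioxan-4-yl]acetaldehyde | O=CC[C@H]1C[C@@H](CCc2ccccc2)OC(C)(C)O1 | intermediate
11 | propane-1,3-diol | OCCCO | starting material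
12 | sodium 3-hydroxypropan-1-olate | [Na+].[O-]CCCO | intermediate (not isolated)
13 | 3-[(4-methoxyphenyl)methoxy]propan-1-ol | OCCCOCc1ccc(OC)cc1 | intermediate
14 | 3-[(4-methoxyphenyl)methoxy]propanal | O=CCCOCc1ccc(OC)cc1 | intermediate
15 | propargyl bromide (3-bromoprop-1-yne) | C#CCBr | starting material
16 | propa-1,2-dienylmagnesium bromide | C=C=C[Mg]Br | intermediate (not isolated)
17 | dimethyl propa-1,2-dienylboronate | C=C=CB(OC)OC | intermediate (not isolated)
18 | propa-1,2-dienylboronic acid | C=C=CB(O)O | intermediate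
19 | 5,5-dimethyl-2-(propa-1,2-dienyl)-1,3,2-dioxaborinane | C=C=CB1OCC(C)(C)CO1 | intermediate
20 | 2-[(1E)-3-(diisopinocampheylboranyl)prop-1-en-1-yl]-5,5-dimethyl-1,3,2-dioxaborinane (isopinocampheyl groups from (−)-α-pinene) | CC1(C)COB(/C=C/CB([C@H]2C[C@H]3C[C@@H]([C@@H]2C)C3(C)C)[C@H]2C[C@H]3C[C@@H]([C@@H]2C)C3(C)C)OC1 | intermediate (not isolated)
21 | 2-[(3S,4R)-3-(diisopinocampheylboranyloxy)-1-[(4-methoxyphenyl)methoxy]hex-5-en-4-yl]-5,5-dimethyl-1,3,2-dioxaborinane | C=C[C@@H](B1OCC(C)(C)CO1)[C@H](CCOCc1ccc(OC)cc1)OB([C@H]1C[C@H]2C[C@@H]([C@@H]1C)C2(C)C)[C@H]1C[C@H]2C[C@@H]([C@@H]1C)C2(C)C | intermediate (not isolated)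
22 | diol 23 carrying the diisopinocampheylboryl group on O6 and the 5,5-dimethyl-1,3,2-dioxaborinan-2-yl group on O4' | CC1(C)COB(OC1)O[C@H](C/C=C/[C@@H](OB([C@H]1C[C@H]2C[C@@H]([C@@H]1C)C2(C)C)[C@H]1C[C@H]2C[C@@H]([C@@H]1C)C2(C)C)CCOCc1ccc(OC)cc1)C[C@H]2C[C@@H](CCc3ccccc3)OC(C)(C)O2 | intermediate (not isolated)
23 | (3S,4E,7R)-8-[(4S,6R)-2,2-dimethyl-6-(2-phenylethyl)-1,3-dioxan-4-yl]-1-[(4-methoxyphenyl)methoxy]oct-4-ene-3,7-diol | O[C@H](C/C=C/[C@@H](O)CCOCc1ccc(OC)cc1)C[C@H]2C[C@@H](CCc3ccccc3)OC(C)(C)O2 | intermediate
24 | (3S,4E,7R)-8-[(4S,6R)-2,2-dimethyl-6-(2-phenylethyl)-1,3-dioxan-4-yl]oct-4-ene-1,3,7-triol | O[C@H](C/C=C/[C@@H](O)CCO)C[C@H]2C[C@@H](CCc3ccccc3)OC(C)(C)O2 | intermediate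
25 | (3S,4E,7R)-8-[(4S,6R)-2,2-dimethyl-6-(2-phenylethyl)-1,3-dioxan-4-yl]-3,7-dihydroxyoct-4-enal | O[C@H](C/C=C/[C@@H](O)CC=O)C[C@H]2C[C@@H](CCc3ccccc3)OC(C)(C)O2 | intermediate
26 | methyl (2Z,5S,6E,9R)-10-[(4S,6R)-2,2-dimethyl-6-(2-phenylethyl)-1,3-dioxan-4-yl]-5,9-dihydroxydeca-2,6-dienoate | O[C@H](C/C=C/[C@@H](O)C/C=C\C(=O)OC)C[C@H]2C[C@@H](CCc3ccccc3)OC(C)(C)O2 | intermediate (not isolated)
27 | (6S)-6-[(1E,4R)-5-[(4S,6R)-2,2-dimethyl-6-(2-phenylethyl)-1,3-dioxan-4-yl]-4-hydroxypent-1-en-1-yl]-5,6-dihydro-2H-pyran-2-one | O[C@H](C/C=C/[C@@H]1CC=CC(=O)O1)C[C@H]2C[C@@H](CCc3ccccc3)OC(C)(C)O2 | intermediate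
28 | (2R,4E)-1-[(4R,6R)-2,2-dimethyl-6-(2-phenylethyl)-1,3-dioxan-4-yl]-5-[(2S)-6-oxo-3,6-dihydro-2H-pyran-2-yl]pent-4-en-2-yl acetate | CC(=O)O[C@H](C/C=C/[C@@H]1CC=CC(=O)O1)C[C@H]2C[C@@H](CCc3ccccc3)OC(C)(C)O2 | intermediate
29 | (6S)-6-[(1E,4R,6R,8R)-4-acetoxy-6,8-dihydroxy-10-phenyldec-1-en-1-yl]-5,6-dihydro-2H-pyran-2-one | CC(=O)O[C@H](C/C=C/[C@@H]1CC=CC(=O)O1)C[C@H](O)C[C@H](O)CCc1ccccc1 | target

## Step count and least certain steps

Total: 16 steps (six to 10, two to 14, two to 19, the three-component union, five to the target). The preparation of the stock borane is not counted. Longest linear sequence: 12 steps (1 to 6, then 11 to 16).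

**Step 11 (key step).** The most likely failures are incomplete equilibration to the E reagent, and a slow second allylboration of a chiral β-alkoxy aldehyde that is the limiting component; either would erode the E-selectivity and the 1,5-anti relay. A further risk is consumption of the limiting aldehyde by residual dialkylallylborane if the stoichiometry of the first stage is off. A stepwise fallback sets out from 10 and 14 and comes back at 23.

- Brown allylboration of 10 with the allyldiisopinocampheylborane derived from (−)-α-pinene should give (2R)-1-[(4S,6R)-2,2-dimethyl-6-(2-phenylethyl)-1,3-dioxan-4-yl]pent-4-en-2-ol F1.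
- Vinylmagnesium bromide adds to 14 to give racemic 5-[(4-methoxyphenyl)methoxy]pent-1-en-3-ol F2.
- Cross-metathesis of F1 with an excess of F2 (second-generation Hoveyda–Grubbs catalyst) joins C1'=C2' as the E-alkene and gives (4E,7R)-8-[(4S,6R)-2,2-dimethyl-6-(2-phenylethyl)-1,3-dioxan-4-yl]-1-[(4-methoxyphenyl)methoxy]oct-4-ene-3,7-diol as both C3 epimers F3.
- MnO2 oxidises only the allylic hydroxyl, converging the epimers on (4E,7R)-8-[(4S,6R)-2,2-dimethyl-6-(2-phenylethyl)-1,3-dioxan-4-yl]-7-hydroxy-1-[(4-methoxyphenyl)methoxy]oct-4-en-3-one F4.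
- Corey–Bakshi–Shibata reduction with the (R)-methyl oxazaborolidine and BH3·SMe2, with the alkenyl group acting as the large substituent, should set 6S and give 23.

**Step 14 (with the aldehyde of step 13).** The most likely failures are base- or acid-induced loss of water from the β-hydroxy aldehyde towards a conjugated dienal, a lower Z-selectivity with free hydroxyls present, and incomplete ring closure. A protected fallback sets out from 23 and comes back at 27.

- Silylation of both hydroxyls (Et3SiOTf, 2,6-lutidine) gives (3S,4E,7R)-8-[(4R,6R)-2,2-dimethyl-6-(2-phenylethyl)-1,3-dioxan-4-yl]-1-[(4-methoxyphenyl)methoxy]-3,7-bis(triethylsilyloxy)oct-4-ene F8.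
- Buffered DDQ cleaves the benzyl ether, now with no neighbouring hydroxyl, to (3S,4E,7R)-8-[(4R,6R)-2,2-dimethyl-6-(2-phenylethyl)-1,3-dioxan-4-yl]-3,7-bis(triethylsilyloxy)oct-4-en-1-ol F9.
- Dess–Martin oxidation gives the stable β-silyloxy aldehyde (3S,4E,7R)-8-[(4R,6R)-2,2-dimethyl-6-(2-phenylethyl)-1,3-dioxan-4-yl]-3,7-bis(triethylsilyloxy)oct-4-enal F10.
- Still–Gennari olefination gives methyl (2Z,5S,6E,9R)-10-[(4R,6R)-2,2-dimethyl-6-(2-phenylethyl)-1,3-dioxan-4-yl]-5,9-bis(triethylsilyloxy)deca-2,6-dienoate F11.
- Buffered HF·pyridine removes both silyl groups and closes the lactone to 27.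

**Step 12.** The most likely failures are capture of the benzylic cation by the neighbouring C6 hydroxyl (oxidative acetal formation) and further oxidation of that acetal or of the allylic alcohol. The fallback changes the protecting group of the first aldehyde; it sets out from 11 and comes back at 24.

- Mono-silylation of 11 (NaH, tert-butyldimethylsilyl chloride) gives 3-[tert-butyl(dimethyl)silyl]oxypropan-1-ol F5.
- Oxidation as in step 8 gives 3-[tert-butyl(dimethyl)silyl]oxypropanal F6.
- F6 takes the place of 14 in the double allylboration with 19 and 10 and gives (3S,4E,7R)-1-[tert-butyl(dimethyl)silyl]oxy-8-[(4S,6R)-2,2-dimethyl-6-(2-phenylethyl)-1,3-dioxan-4-yl]oct-4-ene-3,7-diol F7.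
- Bu4NF removes the primary silyl ether to give 24.

**Step 16.** The most likely failure is acid-promoted migration of the acetyl group from O4' to the newly freed O6' or O8' while the acetal is hydrolysed. The fallback replaces the acetal by silyl ethers that are removed with fluoride; it sets out from 7 and comes back at 29.

- Silylation of 7 (tert-butyldimethylsilyl triflate, 2,6-lutidine) gives tert-butyl (3R,5R)-3,5-bis[tert-butyl(dimethyl)silyloxy]-7-phenylheptanoate F12.
- LiAlH4 gives (3S,5R)-3,5-bis[tert-butyl(dimethyl)silyloxy]-7-phenylheptan-1-ol F13.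
- Dess–Martin oxidation gives (3R,5R)-3,5-bis[tert-butyl(dimethyl)silyloxy]-7-phenylheptanal F14.
- The double allylboration with 19 and 14 gives (3S,4E,7R,9S,11R)-9,11-bis[tert-butyl(dimethyl)silyloxy]-1-[(4-methoxyphenyl)methoxy]-13-phenyltridec-4-ene-3,7-diol F15.
- Buffered DDQ gives (3S,4E,7R,9S,11R)-9,11-bis[tert-butyl(dimethyl)silyloxy]-13-phenyltridec-4-ene-1,3,7-triol F16.
- TEMPO/PhI(OAc)2 gives (3S,4E,7R,9S,11R)-9,11-bis[tert-butyl(dimethyl)silyloxy]-3,7-dihydroxy-13-phenyltridec-4-enal F17.
- Still–Gennari olefination and lactonisation give (6S)-6-[(1E,4R,6S,8R)-6,8-bis[tert-butyl(dimethyl)silyloxy]-4-hydroxy-10-phenyldec-1-en-1-yl]-5,6-dihydro-2H-pyran-2-one F18.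
- Acetylation gives (1E,4R,6S,8R)-6,8-bis[tert-butyl(dimethyl)silyloxy]-1-[(2S)-6-oxo-3,6-dihydro-2H-pyran-2-yl]-10-phenyldec-1-en-4-yl acetate F19.
- HF·pyridine removes both silyl ethers to give 29.

## Further compounds

F1 | step 11 | (2R)-1-[(4S,6R)-2,2-dimethyl-6-(2-phenylethyl)-1,3-dioxan-4-yl]pent-4-en-2-ol | C=CC[C@@H](O)C[C@H]1C[C@@H](CCc2ccccc2)OC(C)(C)O1
F2 | step 11 | racemic 5-[(4-methoxyphenyl)methoxy]pent-1-en-3-ol | C=CC(O)CCOCc1ccc(OC)cc1
F3 | step 11 | (4E,7R)-8-[(4S,6R)-2,2-dimethyl-6-(2-phenylethyl)-1,3-dioxan-4-yl]-1-[(4-methoxyphenyl)methoxy]oct-4-ene-3,7-diol, both C3 epimers | O[C@H](C/C=C/C(O)CCOCc1ccc(OC)cc1)C[C@H]2C[C@@H](CCc3ccccc3)OC(C)(C)O2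
F4 | step 11 | (4E,7R)-8-[(4S,6R)-2,2-dimethyl-6-(2-phenylethyl)-1,3-dioxan-4-yl]-7-hydroxy-1-[(4-methoxyphenyl)methoxy]oct-4-en-3-one | O[C@H](C/C=C/C(=O)CCOCc1ccc(OC)cc1)C[C@H]2C[C@@H](CCc3ccccc3)OC(C)(C)O2
F5 | step 12 | 3-[tert-butyl(dimethyl)silyl]oxypropan-1-ol | OCCCO[Si](C)(C)C(C)(C)C
F6 | step 12 | 3-[tert-butyl(dimethyl)silyl]oxypropanal | O=CCCO[Si](C)(C)C(C)(C)C
F7 | step 12 | (3S,4E,7R)-1-[tert-butyl(dimethyl)silyl]oxy-8-[(4S,6R)-2,2-dimethyl-6-(2-phenylethyl)-1,3-dioxan-4-yl]oct-4-ene-3,7-diol | O[C@H](C/C=C/[C@@H](O)CCO[Si](C)(C)C(C)(C)C)C[C@H]2C[C@@H](CCc3ccccc3)OC(C)(C)O2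
F8 | step 14 | (3S,4E,7R)-8-[(4R,6R)-2,2-dimethyl-6-(2-phenylethyl)-1,3-dioxan-4-yl]-1-[(4-methoxyphenyl)methoxy]-3,7-bis(triethylsilyloxy)oct-4-ene | CC[Si](CC)(CC)O[C@H](C/C=C/[C@@H](O[Si](CC)(CC)CC)CCOCc1ccc(OC)cc1)C[C@H]2C[C@@H](CCc3ccccc3)OC(C)(C)O2
F9 | step 14 | (3S,4E,7R)-8-[(4R,6R)-2,2-dimethyl-6-(2-phenylethyl)-1,3-dioxan-4-yl]-3,7-bis(triethylsilyloxy)oct-4-en-1-ol | CC[Si](CC)(CC)O[C@H](C/C=C/[C@@H](O[Si](CC)(CC)CC)CCO)C[C@H]2C[C@@H](CCc3ccccc3)OC(C)(C)O2
F10 | step 14 | (3S,4E,7R)-8-[(4R,6R)-2,2-dimethyl-6-(2-phenylethyl)-1,3-dioxan-4-yl]-3,7-bis(triethylsilyloxy)oct-4-enal | CC[Si](CC)(CC)O[C@H](C/C=C/[C@@H](O[Si](CC)(CC)CC)CC=O)C[C@H]2C[C@@H](CCc3ccccc3)OC(C)(C)O2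
F11 | step 14 | methyl (2Z,5S,6E,9R)-10-[(4R,6R)-2,2-dimethyl-6-(2-phenylethyl)-1,3-dioxan-4-yl]-5,9-bis(triethylsilyloxy)deca-2,6-dienoate | CC[Si](CC)(CC)O[C@H](C/C=C/[C@@H](O[Si](CC)(CC)CC)C/C=C\C(=O)OC)C[C@H]2C[C@@H](CCc3ccccc3)OC(C)(C)O2
F12 | step 16 | tert-butyl (3R,5R)-3,5-bis[tert-butyl(dimethyl)silyloxy]-7-phenylheptanoate | CC(C)(C)OC(=O)C[C@H](O[Si](C)(C)C(C)(C)C)C[C@H](O[Si](C)(C)C(C)(C)C)CCc1ccccc1
F13 | step 16 | (3S,5R)-3,5-bis[tert-butyl(dimethyl)silyloxy]-7-phenylheptan-1-ol | OCC[C@H](O[Si](C)(C)C(C)(C)C)C[C@H](O[Si](C)(C)C(C)(C)C)CCc1ccccc1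
F14 | step 16 | (3R,5R)-3,5-bis[tert-butyl(dimethyl)silyloxy]-7-phenylheptanal | O=CC[C@H](O[Si](C)(C)C(C)(C)C)C[C@H](O[Si](C)(C)C(C)(C)C)CCc1ccccc1
F15 | step 16 | (3S,4E,7R,9S,11R)-9,11-bis[tert-butyl(dimethyl)silyloxy]-1-[(4-methoxyphenyl)methoxy]-13-phenyltridec-4-ene-3,7-diol | O[C@H](C/C=C/[C@@H](O)CCOCc1ccc(OC)cc1)C[C@H](O[Si](C)(C)C(C)(C)C)C[C@H](O[Si](C)(C)C(C)(C)C)CCc1ccccc1
F16 | step 16 | (3S,4E,7R,9S,11R)-9,11-bis[tert-butyl(dimethyl)silyloxy]-13-phenyltridec-4-ene-1,3,7-triol | O[C@H](C/C=C/[C@@H](O)CCO)C[C@H](O[Si](C)(C)C(C)(C)C)C[C@H](O[Si](C)(C)C(C)(C)C)CCc1ccccc1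
F17 | step 16 | (3S,4E,7R,9S,11R)-9,11-bis[tert-butyl(dimethyl)silyloxy]-3,7-dihydroxy-13-phenyltridec-4-enal | O[C@H](C/C=C/[C@@H](O)CC=O)C[C@H](O[Si](C)(C)C(C)(C)C)C[C@H](O[Si](C)(C)C(C)(C)C)CCc1ccccc1
F18 | step 16 | (6S)-6-[(1E,4R,6S,8R)-6,8-bis[tert-butyl(dimethyl)silyloxy]-4-hydroxy-10-phenyldec-1-en-1-yl]-5,6-dihydro-2H-pyran-2-one | O[C@H](C/C=C/[C@@H]1CC=CC(=O)O1)C[C@H](O[Si](C)(C)C(C)(C)C)C[C@H](O[Si](C)(C)C(C)(C)C)CCc1ccccc1
F19 | step 16 | (1E,4R,6S,8R)-6,8-bis[tert-butyl(dimethyl)silyloxy]-1-[(2S)-6-oxo-3,6-dihydro-2H-pyran-2-yl]-10-phenyldec-1-en-4-yl acetate | CC(=O)O[C@H](C/C=C/[C@@H]1CC=CC(=O)O1)C[C@H](O[Si](C)(C)C(C)(C)C)C[C@H](O[Si](C)(C)C(C)(C)C)CCc1ccccc1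
A1 | alternative 1 | (1R,5S)-3,3-dimethyl-2,4-dioxabicyclo[3.3.1]nonan-7-one (meso) | O=C1C[C@H]2C[C@@H](C1)OC(C)(C)O2
A2 | alternative 1 | 8,8-dimethyl-3,7,9-trioxabicyclo[4.3.1]decan-4-one (enantiomer with C6' and C8' as in the target) | O=C1C[C@H]2C[C@@H](CO1)OC(C)(C)O2
A3 | alternative 2 | 2-(tert-butyldimethylsilyl)-1,3-dithiane | CC(C)(C)[Si](C)(C)C1SCCCS1
A4 | alternative 2 | (2R)-2-(2-phenylethyl)oxirane | C1O[C@@H]1CCc1ccccc1
A5 | alternative 2 | (2R)-2-(prop-2-en-1-yl)oxirane | C=CC[C@@H]1CO1
A6 | alternative 2 | (2R)-1-{2-[(2R)-2-(tert-butyldimethylsilyloxy)-4-phenylbutyl]-1,3-dithian-2-yl}pent-4-en-2-ol | C=CC[C@@H](O)CC1(SCCCS1)C[C@@H](CCc2ccccc2)O[Si](C)(C)C(C)(C)C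
A7 | alternative 3 | (E)-1-methoxybuta-1,3-diene | CO/C=C/C=C
A8 | alternative 3 | (2R,4E)-1-[(4R,6R)-2,2-dimethyl-6-(2-phenylethyl)-1,3-dioxan-4-yl]-6-oxohex-4-en-2-yl acetate | O=C/C=C/C[C@@H](OC(C)=O)C[C@H]1C[C@@H](CCc2ccccc2)OC(C)(C)O1
A9 | alternative 3 | (2R,4E)-1-[(4R,6R)-2,2-dimethyl-6-(2-phenylethyl)-1,3-dioxan-4-yl]-5-[(2S)-6-methoxy-3,6-dihydro-2H-pyran-2-yl]pent-4-en-2-yl acetate (anomeric centre undefined) | COC1C=CC[C@@H](/C=C/C[C@@H](OC(C)=O)C[C@H]2C[C@@H](CCc3ccccc3)OC(C)(C)O2)O1
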